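You have no constants for these flasks, so count turnovers instead.

| flask | X | E | L | remark | time |
|---|---|---|---|---|---|
| Sunday's | 0.42 M | 0.84 M | 0.066 M | run made earlier |  |
| Thursday's | 0.42 M | 0.84 M | 0.91 M | run made earlier |  |
| teal | 0.42 M | 0.840 M | 0.100 M |  | 30 h |
| violet | 0.42 M | 0.840 M | 0.200 M |  | 30 h |
| green | 0.42 M | 0.840 M | 0.400 M |  | 30 h |
| red | 0.42 M | 0.840 M | 0.800 M |  | 30 h |
| ochre | 0.42 M | 0.840 M | 1.50 M |  | 30 h |

| run | time / h | Z / % | X / % |
|---|---|---|---|
| Sunday's | 8.00 | 58.4 | 14.7 |
| Sunday's | 15.0 | 51.6 | 15.0 |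
| Sunday's | 25.0 | 42.8 | 18.3 |
| Sunday's | 30.0 | 37.1 | 18.7 |
| Thursday's | 8.00 | 22.6 | 40.9 |
| Thursday's | 15.0 | 17.9 | 40.5 |
| Thursday's | 25.0 | 13.1 | 41.3 |
| Thursday's | 30.0 | 15.1 | 39.5 |

(scatter of a reading: 1 percentage point)

- the earlier runs were read with a standard deviation of 1 percentage point
- "hardly changes" means that all values lie within two and a half points (for a concentration: within two and a half percent of the largest)

- [Z] at the end for teal, violet, green, red, ochre, in this order
- the course of these numbers from the first flask to the last (rises all the way / falls all the way / hardly changes / rises, then falls / falls, then rises)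

The readings are percentages of the pool, X plus L as charged, and that pool differs from run to run, so put them in molarity first. Thursday's pool less its X comes to 0.786 M at 8.00 h and 0.805 M at 30.0 h. That last figure is the turnover count: the pool that has gone to Z or out of sight, taken here as one E per turnover. It stays just under the E charge of 0.84 M, so E looks like the limiting reagent on Thursday.

But Z has to share that count with the unseen loss, which is 45.4% of Thursday's pool at 30.0 h and 44.2% of Sunday's. At Thursday's share, red loses enough to leave 0.251 M of the count for Z. That is above Sunday's Z of 0.180 M, so my reckoning does not put red under that level. At the same share ochre's loss comes to 0.872 M, more than the count, so I put ochre well under Sunday's Z.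

The forecast runs from 0.185 M in teal to 0.19 M in ochre, hardly changes, with Z capped by, in its words, “presumably E being used up”, and my reckoning parts from it at ochre.

The flasks give 0.185 M, 0.198 M, 0.213 M, 0.186 M and 0.0997 M: rises, then falls.

    X ⇌ L (K = 0.00720, k = 8.40 × 10⁻⁵ s⁻¹)
    2 E → J (k = 3.90 × 10⁻⁵ M⁻¹ s⁻¹)
    X + E ⇌ Z (K = 16.0 M⁻¹, k = 4.40 × 10⁻⁴ M⁻¹ s⁻¹)
    E + L → G (k = 0.0170 M⁻¹ s⁻¹)

The unseen product is G. Ochre's Z stands at 0.0997 M in part through the back reaction of L to X together with the time given: without that back reaction it is 4.44 × 10⁻⁴ M, and by 300 h it is 3.64 × 10⁻⁴ M. Ochre holds 0.731 M of G at 30.0 h, so the count leaves 0.0739 M for Z, against 0.0997 M found. In red, the count less G leaves 0.203 M, against 0.186 M found.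

The earlier runs and the new flask stem from a simulated flask with made-up constants, and the scatter is random.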